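**Plan**

- Retrosynthesis cuts ring A at C8–C8a and C4a–C5, leaving only its C4a=C8a edge, which belongs to a γ-pyrone (ring C). It then cuts the C3–C1' bond to ring B, the aryl–prenyl bond and the C3'–O bond.
- Enabling feature: ring A carries OMe at C5 beside the acyl-bearing C4a, a free OH at C7, and hydrogen at C6 and C8. This is the imprint of a 1,1-dimethoxy-3-silyloxybutadiene added across the C4a=C8a edge of ring C.
- Forward order: ring B is functionalised from 2,4,6-tribromoanisole and joined to the preformed pyranone by Suzuki–Miyaura coupling. Ring A is grown last by cycloaddition and aromatisation.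
- The pyranone carbon that becomes C4a carries a phenylsulfinyl group. It activates the C4a=C8a bond and then leaves by thermal syn elimination with the cis H-8a; a halide there would need base to leave from a non-acidic, syn hydrogen.
- Stereochemistry: the target has no stereocentre and no configured double bond. The centres formed in the cycloaddition (C4a, C8a) and the sulfur centre disappear in the same step.

Key step: step 11

Remark: sulfoxide 14 is used as the racemate and tetrabromide 10 as a diastereomer mixture, since all of these stereocentres are removed within the route.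

**Route**

Step 1
Reactants: 1 2,4,6-tribromoanisole
Product: 4 3,5-dibromo-2-methoxyphenol, via dibromoarylmagnesium chloride 2 (not isolated), via dimethyl arylboronate 3 (not isolated)
Conditions: i-PrMgCl·LiCl, THF, −15 °C; B(OMe)3, −15 °C → rt; 30% H2O2, AcOH, 0 °C → rt
Reagents that add atoms: hydrogen peroxide, OO
Why: Bromine–magnesium exchange should occur at one of the two equivalent bromines ortho to the methoxy group, whose oxygen stabilises the ortho carbanion, and borylation followed by peroxide oxidation is the standard conversion of an aryl Grignard reagent into a phenol.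

Step 2
Reactants: 4 3,5-dibromo-2-methoxyphenol
Product: 5 (3,5-dibromo-2-methoxyphenoxy)tri(propan-2-yl)silane
Conditions: TIPSCl, imidazole, DMF, rt
Reagents that add atoms: chlorotri(propan-2-yl)silane, CC(C)[Si](Cl)(C(C)C)C(C)C
Why: Silyl ether formation on a phenol gives a triisopropylsilyl ether that should withstand the organomagnesium, palladium and peroxide steps ahead and is later removed by fluoride without touching the prenyl group or the methyl ethers.

Step 3
Reactants: 5 (3,5-dibromo-2-methoxyphenoxy)tri(propan-2-yl)silane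
Product: 7 [5-bromo-2-methoxy-3-(3-methylbut-2-en-1-yl)phenoxy]tri(propan-2-yl)silane, via bromoarylmagnesium chloride 6 (not isolated)
Conditions: i-PrMgCl·LiCl, THF, −15 °C; Li2CuCl4 (5 mol%), prenyl bromide, −15 → 0 °C
Reagents that add atoms: 1-bromo-3-methylbut-2-ene, CC(C)=CCBr
Why: Regioselective bromine–magnesium exchange should take the bromine ortho to the methoxy group and leave the para bromine, and copper-catalysed allylic substitution at the unhindered primary carbon of prenyl bromide (SN2, not SN2', which would build a quaternary centre) installs the prenyl group.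

Step 4
Reactants: 7 [5-bromo-2-methoxy-3-(3-methylbut-2-en-1-yl)phenoxy]tri(propan-2-yl)silane
Product: 8 2-[4-methoxy-3-(3-methylbut-2-en-1-yl)-5-(triisopropylsilyloxy)phenyl]-4,4,5,5-tetramethyl-1,3,2-dioxaborolane
Conditions: B2pin2, PdCl2(dppf) (3 mol%), KOAc, dioxane, 90 °C
Reagents that add atoms: bis(pinacolato)diboron, CC1(C)OB(B2OC(C)(C)C(C)(C)O2)OC1(C)C
Why: Miyaura borylation of an unhindered aryl bromide, which tolerates the silyl ether and the trisubstituted alkene.

Step 5
Reactants: 9 4H-pyran-4-one
Product: 11 3,5-dibromo-4H-pyran-4-one, via tetrabromooxanone 10 (not isolated)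
Conditions: Br2 (2.1 equiv), CH2Cl2, 0 °C → rt; then Et3N, 0 °C
Reagents that add atoms: bromine, BrBr
Why: α-Bromination of a vinylogous ester by addition–elimination, in which bromine adds across each enol ether double bond and the base then removes the acidic α-hydrogen and expels the β-bromide (E1cB), as in the conversion of chromone into 3-bromochromone.

Step 6
Reactants: 8 arylboronate from step 4; 11 3,5-dibromo-4H-pyran-4-one (three equivalents)
Product: 12 3-bromo-5-[4-methoxy-3-(3-methylbut-2-en-1-yl)-5-(triisopropylsilyloxy)phenyl]-4H-pyran-4-one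
Conditions: Pd(PPh3)4 (5 mol%), K3PO4, dioxane/H2O (10:1), 70 °C
Reagents that add atoms: none
Why: Suzuki–Miyaura coupling, in which zerovalent palladium inserts readily into the carbon–bromine bond α to the pyranone carbonyl, and the excess of the symmetrical dibromide should hold the reaction at the mono-arylated stage.

Step 7
Reactants: 12 3-bromo-5-aryl-4H-pyran-4-one from step 6
Product: 13 3-[4-methoxy-3-(3-methylbut-2-en-1-yl)-5-(triisopropylsilyloxy)phenyl]-5-(phenylsulfanyl)-4H-pyran-4-one
Conditions: PhSH, Pd2(dba)3 (2.5 mol%), Xantphos (5 mol%), i-Pr2NEt, degassed dioxane, 90 °C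
Reagents that add atoms: benzenethiol, Sc1ccccc1
Why: Palladium-catalysed carbon–sulfur cross-coupling of a heteroaryl-type bromide with a thiol, in which the wide-bite-angle bisphosphine favours C–S reductive elimination and the weak amine base keeps the free thiolate concentration low.

Step 8
Reactants: 13 aryl(phenylsulfanyl)pyranone from step 7
Product: 14 3-[4-methoxy-3-(3-methylbut-2-en-1-yl)-5-(triisopropylsilyloxy)phenyl]-5-(phenylsulfinyl)-4H-pyran-4-one
Conditions: 30% H2O2 (1.1 equiv), (CF3)2CHOH, rt
Reagents that add atoms: hydrogen peroxide, OO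
Why: Chemoselective sulfide-to-sulfoxide oxidation, in which hexafluoroisopropanol activates hydrogen peroxide by hydrogen bonding and deactivates the sulfoxide towards over-oxidation while the trisubstituted alkene is not epoxidised; the new sulfur stereocentre forms as a racemate, which does not matter.

Step 9
Reactants: 15 1,1-dimethoxyethene; 16 acetyl chloride
Product: 17 4,4-dimethoxybut-3-en-2-one
Conditions: Et3N, Et2O, 0 °C → rt
Reagents that add atoms: none
Why: C-Acylation of a ketene acetal at its nucleophilic methylene carbon by an acid chloride, with the amine removing hydrogen chloride to restore the ketene acetal double bond.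

Step 10
Reactants: 17 4,4-dimethoxybut-3-en-2-one
Product: 18 1,1-dimethoxy-3-(trimethylsilyloxy)buta-1,3-diene
Conditions: TMSOTf, Et3N, Et2O, 0 °C
Reagents that add atoms: trimethylsilyl trifluoromethanesulfonate, C[Si](C)(C)OS(=O)(=O)C(F)(F)F
Why: Soft enolisation and O-silylation of the methyl ketone (silyl dienol ether formation) gives the 2-silyloxy diene, which is used at once.

Step 11
Reactants: 14 aryl(phenylsulfinyl)pyranone from step 8; 18 1,1-dimethoxy-3-(trimethylsilyloxy)buta-1,3-diene (2.5 equivalents)
Product: 22 7-hydroxy-5-methoxy-3-[4-methoxy-3-(3-methylbut-2-en-1-yl)-5-(triisopropylsilyloxy)phenyl]-4H-chromen-4-one, via sulfinyl cycloadduct 19 (not isolated), via dihydrochromenone ketal 20 (not isolated), via aryl trimethylsilyl ether 21 (not isolated)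
Conditions: toluene, 25 → 80 °C; then PPTS, THF/H2O, rt
Reagents that add atoms: none
Why: Proposed new method: the electron-rich methylene terminus of diene 18 should bond to C6 of the pyranone, which is β to both the carbonyl and the sulfinyl group, while the ketene acetal carbon bonds to the sulfinyl-bearing C5, in a polar and possibly stepwise [4+2] cycloaddition that forms C8–C8a and C4a–C5 and closes ring A as a six-membered ring, suprafacially on the pyranone. The closest known reaction type is the tandem Diels–Alder/sulfoxide elimination of 2-sulfinyl quinones and 2-sulfinyl enones with alkoxy silyloxy dienes, together with cycloadditions of chromones that carry an acceptor at C3. In the cis-fused adduct 19 the sulfinyl oxygen lies syn to H-8a, so benzenesulfenic acid should leave by thermal syn elimination (Ei) and restore the C4a=C8a bond without any base that could open the pyranone by β-elimination of O1. Ketal 20 then loses methanol by 1,4-elimination to give the aromatic silyl ether 21, and the mild acid work-up frees the C7 hydroxyl. The two carbon stereocentres formed (C4a, C8a) are erased on aromatisation, so no stereocontrol is required. The step needs selectivity for the C5=C6 over the C2=C3 double bond of the pyranone and for the head-to-tail orientation: the sulfinyl group activates only its own double bond, the aryl group shields the other, and the polarity of diene and acceptor places the methoxy group at C5 and the hydroxyl at C7.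

Step 12
Reactants: 22 7-hydroxy-5-methoxy-3-[4-methoxy-3-(3-methylbut-2-en-1-yl)-5-(triisopropylsilyloxy)phenyl]-4H-chromen-4-one
Product: 23 7-hydroxy-3-[3-hydroxy-4-methoxy-5-(3-methylbut-2-en-1-yl)phenyl]-5-methoxy-4H-chromen-4-one
Conditions: TBAF, AcOH, THF, 0 °C
Reagents that add atoms: none
Why: Fluoride-induced cleavage of the aryl silyl ether (desilylation), buffered with acetic acid so that the chromone and the prenyl group are not exposed to strong base or acid.

**Compound list**

1 | 2,4,6-tribromoanisole (1,3,5-tribromo-2-methoxybenzene) | COc1c(Br)cc(Br)cc1Br | starting material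
2 | (3,5-dibromo-2-methoxyphenyl)magnesium chloride | COc1c([Mg]Cl)cc(Br)cc1Br | intermediate
3 | dimethyl (3,5-dibromo-2-methoxyphenyl)boronate | COB(OC)c1cc(Br)cc(Br)c1OC | intermediate
4 | 3,5-dibromo-2-methoxyphenol | COc1c(O)cc(Br)cc1Br | intermediate
5 | (3,5-dibromo-2-methoxyphenoxy)tri(propan-2-yl)silane | COc1c(O[Si](C(C)C)(C(C)C)C(C)C)cc(Br)cc1Br | intermediate
6 | [5-bromo-2-methoxy-3-(triisopropylsilyloxy)phenyl]magnesium chloride | COc1c(O[Si](C(C)C)(C(C)C)C(C)C)cc(Br)cc1[Mg]Cl | intermediate
7 | [5-bromo-2-methoxy-3-(3-methylbut-2-en-1-yl)phenoxy]tri(propan-2-yl)silane | COc1c(O[Si](C(C)C)(C(C)C)C(C)C)cc(Br)cc1CC=C(C)C | intermediate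
8 | 2-[4-methoxy-3-(3-methylbut-2-en-1-yl)-5-(triisopropylsilyloxy)phenyl]-4,4,5,5-tetramethyl-1,3,2-dioxaborolane | COc1c(O[Si](C(C)C)(C(C)C)C(C)C)cc(B2OC(C)(C)C(C)(C)O2)cc1CC=C(C)C | intermediate
9 | 4H-pyran-4-one | O=c1ccocc1 | starting material
10 | 2,3,5,6-tetrabromooxan-4-one (diastereomer mixture, configuration not defined) | O=C1C(Br)C(Br)OC(Br)C1Br | intermediate
11 | 3,5-dibromo-4H-pyran-4-one | O=c1c(Br)cocc1Br | intermediate
12 | 3-bromo-5-[4-methoxy-3-(3-methylbut-2-en-1-yl)-5-(triisopropylsilyloxy)phenyl]-4H-pyran-4-one | O=c1c(Br)cocc1-c2cc(O[Si](C(C)C)(C(C)C)C(C)C)c(OC)c(CC=C(C)C)c2 | intermediate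
13 | 3-[4-methoxy-3-(3-methylbut-2-en-1-yl)-5-(triisopropylsilyloxy)phenyl]-5-(phenylsulfanyl)-4H-pyran-4-one | O=c1c(Sc2ccccc2)cocc1-c3cc(O[Si](C(C)C)(C(C)C)C(C)C)c(OC)c(CC=C(C)C)c3 | intermediate
14 | 3-[4-methoxy-3-(3-methylbut-2-en-1-yl)-5-(triisopropylsilyloxy)phenyl]-5-(phenylsulfinyl)-4H-pyran-4-one (racemic at sulfur) | O=c1c(S(=O)c2ccccc2)cocc1-c3cc(O[Si](C(C)C)(C(C)C)C(C)C)c(OC)c(CC=C(C)C)c3 | intermediate
15 | 1,1-dimethoxyethene | C=C(OC)OC | starting material
16 | acetyl chloride | CC(=O)Cl | starting material
17 | 4,4-dimethoxybut-3-en-2-one | CC(=O)C=C(OC)OC | intermediate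
18 | 1,1-dimethoxy-3-(trimethylsilyloxy)buta-1,3-diene | COC(OC)=CC(=C)O[Si](C)(C)C | intermediate
19 | 5,5-dimethoxy-3-[4-methoxy-3-(3-methylbut-2-en-1-yl)-5-(triisopropylsilyloxy)phenyl]-4a-(phenylsulfinyl)-7-(trimethylsilyloxy)-4a,5,8,8a-tetrahydro-4H-chromen-4-one, cis ring fusion (H-8a and the sulfinyl group on the same face), racemic, both sulfur epimers | O=C1C(c3cc(O[Si](C(C)C)(C(C)C)C(C)C)c(OC)c(CC=C(C)C)c3)=CO[C@@H]2CC(O[Si](C)(C)C)=CC(OC)(OC)[C@]12S(=O)c4ccccc4 | intermediate
20 | 5,5-dimethoxy-3-[4-methoxy-3-(3-methylbut-2-en-1-yl)-5-(triisopropylsilyloxy)phenyl]-7-(trimethylsilyloxy)-5,8-dihydro-4H-chromen-4-one | O=c1c(-c3cc(O[Si](C(C)C)(C(C)C)C(C)C)c(OC)c(CC=C(C)C)c3)coc2CC(O[Si](C)(C)C)=CC(OC)(OC)c12 | intermediate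
21 | 5-methoxy-3-[4-methoxy-3-(3-methylbut-2-en-1-yl)-5-(triisopropylsilyloxy)phenyl]-7-(trimethylsilyloxy)-4H-chromen-4-one | COc1cc(O[Si](C)(C)C)cc2occ(-c3cc(O[Si](C(C)C)(C(C)C)C(C)C)c(OC)c(CC=C(C)C)c3)c(=O)c12 | intermediate
22 | 7-hydroxy-5-methoxy-3-[4-methoxy-3-(3-methylbut-2-en-1-yl)-5-(triisopropylsilyloxy)phenyl]-4H-chromen-4-one | COc1cc(O)cc2occ(-c3cc(O[Si](C(C)C)(C(C)C)C(C)C)c(OC)c(CC=C(C)C)c3)c(=O)c12 | intermediate
23 | 7-hydroxy-3-[3-hydroxy-4-methoxy-5-(3-methylbut-2-en-1-yl)phenyl]-5-methoxy-4H-chromen-4-one | COc1c(O)cc(-c2coc3cc(O)cc(OC)c3c2=O)cc1CC=C(C)C | target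

**Step count and risks**

Total step count: 12.
Longest linear sequence: 9 steps (steps 1, 2, 3, 4, 6, 7, 8, 11, 12).

Steps most likely to fail:

1. Step 11. The ring oxygen donates into the C5=C6 bond of the pyranone and may slow the cycloaddition so much that the diene is lost to hydrolysis or oligomerisation first. A stepwise addition may also be diverted by silyl transfer or by opening of the C8a–O1 bond before the sulfoxide has left. The fallback uses known chemistry, sets out from boronate 8 and rejoins the route at 23, with ring A taken from a preformed acetophenone. 1-(2,4-Dihydroxy-6-methoxyphenyl)ethanone F1 would be silylated at the non-chelated hydroxyl (TIPSCl, imidazole) to 1-[2-hydroxy-6-methoxy-4-(triisopropylsilyloxy)phenyl]ethanone F2. Condensation with N,N-dimethylformamide dimethyl acetal would give the enaminone (E)-3-(dimethylamino)-1-[2-hydroxy-6-methoxy-4-(triisopropylsilyloxy)phenyl]prop-2-en-1-one F3. Cyclisation with iodine and pyridine would give 3-iodo-5-methoxy-7-(triisopropylsilyloxy)-4H-chromen-4-one F4. Suzuki–Miyaura coupling of this iodide with 8 should give 5-methoxy-3-[4-methoxy-3-(3-methylbut-2-en-1-yl)-5-(triisopropylsilyloxy)phenyl]-7-(triisopropylsilyloxy)-4H-chromen-4-one F5, and TBAF/AcOH would remove both silyl groups to give 23.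

2. Step 7. The thiolate may add in conjugate fashion to C6 of the bromopyranone and then expel bromide from the neighbouring carbon (cine substitution), or open the ring, faster than palladium inserts into the carbon–bromine bond. The fallback sets out from 12 and rejoins at 14, and it reverses the polarity so that sulfur arrives as an electrophile. Bromine–magnesium exchange (i-PrMgCl·LiCl, THF, −40 °C) would give [5-[4-methoxy-3-(3-methylbut-2-en-1-yl)-5-(triisopropylsilyloxy)phenyl]-4-oxo-4H-pyran-3-yl]magnesium chloride F6, and methyl benzenesulfinate would convert it directly into sulfoxide 14, which also makes step 8 unnecessary.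

3. Step 6. A second coupling at the remaining bromide and attack of hydroxide on the electrophilic dibromopyranone may both erode the mono-arylated product. The fallback sets out from 9 and 8 and rejoins at 12, and it replaces the statistical coupling by a differentiated dihalide. One bromination–dehydrobromination of 9 (Br2, one equivalent, then Et3N) would give 3-bromo-4H-pyran-4-one F7. Iodination of the other α-carbon (I2, pyridine) would give 3-bromo-5-iodo-4H-pyran-4-one F8. Boronate 8 should then couple at the carbon–iodine bond at room temperature with one equivalent of each partner and give 12.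

Further compounds
F1 | step 11 | 1-(2,4-dihydroxy-6-methoxyphenyl)ethanone | CC(=O)c1c(O)cc(O)cc1OC
F2 | step 11 | 1-[2-hydroxy-6-methoxy-4-(triisopropylsilyloxy)phenyl]ethanone | CC(=O)c1c(O)cc(O[Si](C(C)C)(C(C)C)C(C)C)cc1OC
F3 | step 11 | (E)-3-(dimethylamino)-1-[2-hydroxy-6-methoxy-4-(triisopropylsilyloxy)phenyl]prop-2-en-1-one | CN(C)/C=C/C(=O)c1c(O)cc(O[Si](C(C)C)(C(C)C)C(C)C)cc1OC
F4 | step 11 | 3-iodo-5-methoxy-7-(triisopropylsilyloxy)-4H-chromen-4-one | COc1cc(O[Si](C(C)C)(C(C)C)C(C)C)cc2occ(I)c(=O)c12
F5 | step 11 | 5-methoxy-3-[4-methoxy-3-(3-methylbut-2-en-1-yl)-5-(triisopropylsilyloxy)phenyl]-7-(triisopropylsilyloxy)-4H-chromen-4-one | COc1cc(O[Si](C(C)C)(C(C)C)C(C)C)cc2occ(-c3cc(O[Si](C(C)C)(C(C)C)C(C)C)c(OC)c(CC=C(C)C)c3)c(=O)c12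
F6 | step 7 | [5-[4-methoxy-3-(3-methylbut-2-en-1-yl)-5-(triisopropylsilyloxy)phenyl]-4-oxo-4H-pyran-3-yl]magnesium chloride | O=c1c([Mg]Cl)cocc1-c2cc(O[Si](C(C)C)(C(C)C)C(C)C)c(OC)c(CC=C(C)C)c2
F7 | step 6 | 3-bromo-4H-pyran-4-one | O=c1ccocc1Br
F8 | step 6 | 3-bromo-5-iodo-4H-pyran-4-one | O=c1c(I)cocc1Br
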